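**Retrosynthetic overview**

1. Each quinone ring is numbered C1 (carbonyl next to the ring–ring carbon), C2 (methyl), C3 (hydroxyl), C4 (carbonyl), C5 (phenethyl), C6 (ring–ring carbon). The plan rests on the two C5–CH2–CH2–Ph chains: each is cut between its two methylene carbons, i.e. traced back to a CH=CH bond made from a ring-bound formyl group and a benzylic phosphonate, on both halves at once.
2. Each hydroxyquinone ring is traced back to a resorcinol ring carried as its dimethyl ether: the oxygens at C1 and C3 are the phenol oxygens, and the oxygen at C4 is introduced last by oxidation of the single ring C–H.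
3. The C6–C6' bond is cut by reductive homocoupling of an ortho-iodobenzaldehyde; the formyl group first activates the halide and then becomes the side chain.
4. No ring is formed in the route: both carbocycles are the benzene ring of 3,5-dimethoxy-4-methylbenzaldehyde. Order of events: iodination, biaryl coupling, double olefination, hydrogenation, demethylation, oxidation.

Key step: step 3

Assumption: the target SMILES gives no descriptor for the hindered C6–C6' axis, so the biaryl is made and carried as the racemate and no resolution is planned.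

**Route**

Step 1
Reactants: 1 3,5-dimethoxy-4-methylbenzaldehyde
Product: 2 2-iodo-3,5-dimethoxy-4-methylbenzaldehyde
Conditions: NIS (1.05 equiv), CF3CO2H (0.3 equiv), MeCN, rt to 50 °C, dark
Reagents that add atoms: N-iodosuccinimide, O=C1CCC(=O)N1I
Why: Electrophilic aromatic iodination with acid-activated NIS; the two free ring positions are equivalent and each is ortho to one methoxy group and para to the other, so a single monoiodide should form and one equivalent of NIS limits diiodination.

Step 2
Reactants: 2 2-iodo-3,5-dimethoxy-4-methylbenzaldehyde (two molecules)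
Product: 3 4,4',6,6'-tetramethoxy-5,5'-dimethylbiphenyl-2,2'-dicarbaldehyde (racemic axis)
Conditions: activated Cu powder (4 equiv), DMF, 150 °C, Ar
Reagents that add atoms: none
Why: Classical Ullmann reductive homocoupling of an aryl iodide on zerovalent copper, which works best when an electron-withdrawing ortho substituent such as the formyl group flanks the halide and which tolerates aldehydes and aryl ethers.

Step 3
Reactants: 3 4,4',6,6'-tetramethoxy-5,5'-dimethylbiphenyl-2,2'-dicarbaldehyde; 4 diethyl benzylphosphonate
Product: 6 2,2',4,4'-tetramethoxy-3,3'-dimethyl-6,6'-bis[(E)-2-phenylethenyl]biphenyl, via monostyryl monoaldehyde 5 (not isolated)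
Conditions: 4 (3.0 equiv), KOtBu (2.8 equiv), THF, 0 °C, 30 min; then 3, 0 °C to rt (50 °C if conversion stalls)
Reagents that add atoms: none
Why: Twofold Horner–Wadsworth–Emmons olefination: the potassium carbanion of 4 adds to a formyl carbon, the resulting alkoxide closes on phosphorus to a transient oxaphosphetane, and syn-cycloreversion expels diethyl phosphate and leaves the CH=CH bond; monoaldehyde 5 then undergoes the same sequence at its remaining formyl group. The closest known reaction type is the routine stilbene synthesis from aryl aldehydes and benzylphosphonate anions. No ring is closed and no stereocentre is made; the E geometry follows from reversible addition of the aryl-stabilised carbanion and the lower energy of the trans-disposed oxaphosphetane, and is in any case erased by the hydrogenation of step 4. The selectivity that matters is complete reaction of both formyl groups ahead of base-induced hydride transfer between them, which is secured by the absence of α-hydrogens in 3, by pre-forming the carbanion with slightly less base than phosphonate so that no free alkoxide meets the dialdehyde, and by the small steric demand of the benzylic nucleophile.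

Step 4
Reactants: 6 2,2',4,4'-tetramethoxy-3,3'-dimethyl-6,6'-bis[(E)-2-phenylethenyl]biphenyl
Product: 7 2,2',4,4'-tetramethoxy-3,3'-dimethyl-6,6'-bis(2-phenylethyl)biphenyl
Conditions: H2 (1 atm), 10% Pd/C, EtOAc/EtOH, rt
Reagents that add atoms: none
Why: Heterogeneous catalytic hydrogenation of two 1,2-disubstituted styrenic double bonds over Pd/C at 1 atm, conditions under which aryl methyl ethers and benzene rings are inert, so any alkene geometry converges on the same saturated chains.

Step 5
Reactants: 7 2,2',4,4'-tetramethoxy-3,3'-dimethyl-6,6'-bis(2-phenylethyl)biphenyl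
Product: 8 3,3'-dimethyl-6,6'-bis(2-phenylethyl)biphenyl-2,2',4,4'-tetrol
Conditions: BBr3 (8 equiv), CH2Cl2, −78 °C to rt; then H2O, 0 °C
Reagents that add atoms: none
Why: Exhaustive aryl methyl ether cleavage by BBr3 (Lewis acid–base adduct, bromide attack on the O-methyl carbon, hydrolysis of the aryl borates on work-up), for which the saturated chains and the biaryl offer no competing site.

Step 6
Reactants: 8 3,3'-dimethyl-6,6'-bis(2-phenylethyl)biphenyl-2,2',4,4'-tetrol
Product: 9 3,3'-dihydroxy-2,2'-dimethyl-5,5'-bis(2-phenylethyl)-6,6'-bi(cyclohexa-2,5-diene-1,4-dione) (target)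
Conditions: (KSO3)2NO (Fremy's salt, 5 equiv), KH2PO4, H2O/acetone, 0 °C to rt
Reagents that add atoms: dipotassium nitrosodisulfonate (Fremy's salt, (KSO3)2NO), [K+].[K+].[O]N(S(=O)(=O)[O-])S(=O)(=O)[O-]
Why: Teuber oxidation: the nitroxide radical abstracts a phenolic hydrogen and a second equivalent delivers oxygen to the only free ring carbon, which is para to one hydroxyl and ortho to the other, so either mode of attack should give, after tautomerisation, the same 2-hydroxy-1,4-benzoquinone on each ring.

**Compound list**

1 | 3,5-dimethoxy-4-methylbenzaldehyde | COc1cc(C=O)cc(OC)c1C | starting material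
2 | 2-iodo-3,5-dimethoxy-4-methylbenzaldehyde | COc1cc(C=O)c(I)c(OC)c1C | intermediate
3 | 4,4',6,6'-tetramethoxy-5,5'-dimethylbiphenyl-2,2'-dicarbaldehyde | COc1cc(C=O)c(-c2c(C=O)cc(OC)c(C)c2OC)c(OC)c1C | intermediate
4 | diethyl benzylphosphonate | CCOP(=O)(Cc1ccccc1)OCC | starting material
5 | 4,4',6,6'-tetramethoxy-5,5'-dimethyl-2'-[(E)-2-phenylethenyl]biphenyl-2-carbaldehyde | COc1cc(C=O)c(-c2c(/C=C/c3ccccc3)cc(OC)c(C)c2OC)c(OC)c1C | intermediate
6 | 2,2',4,4'-tetramethoxy-3,3'-dimethyl-6,6'-bis[(E)-2-phenylethenyl]biphenyl | COc1cc(/C=C/c2ccccc2)c(-c2c(/C=C/c3ccccc3)cc(OC)c(C)c2OC)c(OC)c1C | intermediate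
7 | 2,2',4,4'-tetramethoxy-3,3'-dimethyl-6,6'-bis(2-phenylethyl)biphenyl | COc1cc(CCc2ccccc2)c(-c2c(CCc3ccccc3)cc(OC)c(C)c2OC)c(OC)c1C | intermediate
8 | 3,3'-dimethyl-6,6'-bis(2-phenylethyl)biphenyl-2,2',4,4'-tetrol | Cc1c(O)cc(CCc2ccccc2)c(-c2c(CCc3ccccc3)cc(O)c(C)c2O)c1O | intermediate
9 | 3,3'-dihydroxy-2,2'-dimethyl-5,5'-bis(2-phenylethyl)-6,6'-bi(cyclohexa-2,5-diene-1,4-dione) | CC1=C(O)C(=O)C(CCc2ccccc2)=C(C2=C(CCc3ccccc3)C(=O)C(O)=C(C)C2=O)C1=O | target

**Step count and risk**

Total step count: 6. Longest linear sequence: 6 steps (1 to 9).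

Steps most likely to fail:

Step 3 (key step). The second olefination may stall at the crowded formyl group of 5, or base may trigger hydride transfer between the two neighbouring formyl groups (intramolecular Cannizzaro–Tishchenko reaction) and consume the dialdehyde. The fallback reverses the polarity of the same C=C bond formation and sets out from 3. Reduction with NaBH4 (MeOH/THF, 0 °C) should give [4,4',6,6'-tetramethoxy-5,5'-dimethylbiphenyl-2,2'-diyl]dimethanol F2. PBr3 (CH2Cl2, 0 °C) should convert it into 2,2'-bis(bromomethyl)-4,4',6,6'-tetramethoxy-5,5'-dimethylbiphenyl F3. Michaelis–Arbuzov reaction with P(OEt)3 (neat, 140 °C) should give tetraethyl [(4,4',6,6'-tetramethoxy-5,5'-dimethylbiphenyl-2,2'-diyl)bis(methylene)]bis(phosphonate) F4. Its dianion (KOtBu, THF, 0 °C to rt) should then react with the unhindered electrophile benzaldehyde in a double Horner–Wadsworth–Emmons reaction, and the route is rejoined at 6.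

Step 2. Reductive loss of iodine without C–C bond formation, and slow coupling at a carbon flanked on both sides, may erode the homocoupling. The fallback replaces the copper-mediated coupling by a palladium cross-coupling of two differently activated halves and sets out from 2. Miyaura borylation (B2pin2, PdCl2(dppf), KOAc, dioxane, 90 °C) should give 3,5-dimethoxy-4-methyl-2-(4,4,5,5-tetramethyl-1,3,2-dioxaborolan-2-yl)benzaldehyde F1. Suzuki–Miyaura coupling of this boronate with a second portion of 2 (Pd(OAc)2, SPhos, K3PO4, toluene/H2O, 100 °C) should deliver the biaryl, and the route is rejoined at 3.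

Step 6. The free bis-resorcinol is lipophilic and very electron-rich, so slow phase transfer, over-oxidation and oxidative coupling of the phenols may compete with clean quinone formation on both rings. The fallback installs the third oxygen before any phenol is unmasked and sets out from 7, bypassing 8.
- Rieche formylation (Cl2CHOMe, TiCl4, CH2Cl2, 0 °C) at the only free position of each dimethoxyarene ring should give 2,2',4,4'-tetramethoxy-3,3'-dimethyl-6,6'-bis(2-phenylethyl)biphenyl-5,5'-dicarbaldehyde F5.
- Baeyer–Villiger (Dakin-type) oxidation with mCPBA (CH2Cl2, rt) should give the corresponding 5,5'-diyl diformate F6.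
- Methanolysis (K2CO3, MeOH) should give 2,2',4,4'-tetramethoxy-3,3'-dimethyl-6,6'-bis(2-phenylethyl)biphenyl-5,5'-diol F7.
- Oxidative demethylation of each para-methoxyphenol unit with (NH4)2Ce(NO3)6 (MeCN/H2O, 0 °C) should give 3,3'-dimethoxy-2,2'-dimethyl-5,5'-bis(2-phenylethyl)-6,6'-bi(cyclohexa-2,5-diene-1,4-dione) F8.
- Hydrolysis of the two vinylogous esters (aqueous NaOH, MeOH, rt, then dilute HCl) should give the target, and the route is rejoined at 9.

**Further compounds**

F1 | step 2 | 3,5-dimethoxy-4-methyl-2-(4,4,5,5-tetramethyl-1,3,2-dioxaborolan-2-yl)benzaldehyde | COc1cc(C=O)c(B2OC(C)(C)C(C)(C)O2)c(OC)c1C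
F2 | step 3 | [4,4',6,6'-tetramethoxy-5,5'-dimethylbiphenyl-2,2'-diyl]dimethanol | COc1cc(CO)c(-c2c(CO)cc(OC)c(C)c2OC)c(OC)c1C
F3 | step 3 | 2,2'-bis(bromomethyl)-4,4',6,6'-tetramethoxy-5,5'-dimethylbiphenyl | COc1cc(CBr)c(-c2c(CBr)cc(OC)c(C)c2OC)c(OC)c1C
F4 | step 3 | tetraethyl [(4,4',6,6'-tetramethoxy-5,5'-dimethylbiphenyl-2,2'-diyl)bis(methylene)]bis(phosphonate) | CCOP(=O)(Cc1cc(OC)c(C)c(OC)c1-c1c(CP(=O)(OCC)OCC)cc(OC)c(C)c1OC)OCC
F5 | step 6 | 2,2',4,4'-tetramethoxy-3,3'-dimethyl-6,6'-bis(2-phenylethyl)biphenyl-5,5'-dicarbaldehyde | COc1c(C=O)c(CCc2ccccc2)c(-c2c(CCc3ccccc3)c(C=O)c(OC)c(C)c2OC)c(OC)c1C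
F6 | step 6 | 2,2',4,4'-tetramethoxy-3,3'-dimethyl-6,6'-bis(2-phenylethyl)biphenyl-5,5'-diyl diformate | COc1c(OC=O)c(CCc2ccccc2)c(-c2c(CCc3ccccc3)c(OC=O)c(OC)c(C)c2OC)c(OC)c1C
F7 | step 6 | 2,2',4,4'-tetramethoxy-3,3'-dimethyl-6,6'-bis(2-phenylethyl)biphenyl-5,5'-diol | COc1c(O)c(CCc2ccccc2)c(-c2c(CCc3ccccc3)c(O)c(OC)c(C)c2OC)c(OC)c1C
F8 | step 6 | 3,3'-dimethoxy-2,2'-dimethyl-5,5'-bis(2-phenylethyl)-6,6'-bi(cyclohexa-2,5-diene-1,4-dione) | CC1=C(OC)C(=O)C(CCc2ccccc2)=C(C2=C(CCc3ccccc3)C(=O)C(OC)=C(C)C2=O)C1=O
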